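(The numbers in the tables come from a simulation on assumed constants; the scatter is artificial.)

The share of X in X plus L at 3.0 min cannot be read from these runs: the first reading comes at 0.500 h in the dawn run, and X there reads 1% with a scatter of 1.5 percentage points. So I reckon it from readings that carry more weight.

| setting | dawn | noon | flask |
|---|---|---|---|
| Z | 7.5 mM | 30 mM | 15 mM |
| remark | run made earlier | run made earlier |  |
| time |  |  | 6.0 h |

| run | time / h | X / % | L / % |
|---|---|---|---|
| dawn | 0.500 | 1 | 11 |
| dawn | 1.00 | 0 | 22 |
| dawn | 2.00 | 1 | 32 |
| dawn | 4.00 | 3 | 35 |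
| dawn | 8.00 | 3 | 35 |
| noon | 0.667 | 0 | 14 |
| noon | 2.00 | 1 | 27 |
| noon | 3.00 | 2 | 28 |
| noon | 5.00 | 5 | 28 |
| noon | 8.00 | 7 | 28 |

(scatter of a reading: 1.5 percentage points)

1. share of X in X plus L at 3.0 min
2. share of X in X plus L at 6.0 h



I carry the branching share b, which is X over X plus L as the two first form (the kinetic selectivity). I pool both runs, since 15 mM lies at the geometric mean of their charges. One way takes the readings up to 2.00 h: X sums to 3.00% and L to 106%, so b is 2.75%. The other way uses different X readings: those at 8.00 h average a stream w of 0.00625 h⁻¹ of the charge, and the first L readings give a rate u of 0.215 h⁻¹, so w/(w+u) is 2.83%. The two agree, so the readings ask for no lag in X, and I take b for the early time.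

At 6.0 h the stream gives 3.75% of X against an L plateau of 31.5%, a share of 10.6%. Pooling the last two readings of each run gives 12.5% instead. The two part by 1.9 points. The pool holds the noon X reading of 5% at 5.00 h, which stands 1.9 points above the stream, against a scatter of 1.5 points, and the noon X reading of 7% at 8.00 h feeds both ways, so neither is clean. I keep 10.6% as my reckoning, with that gap as its uncertainty.

The forecast gives 1% at 3.0 min, adding “the data barely constrain it”, and 12% at 6.0 h; my early share stands above it and my late share below it.

The flask gives 4.25% at 3.0 min and 8.26% at 6.0 h.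

    Z ⇌ L (K = 2.10, k = 0.340 h⁻¹)
    Z ⇌ X (K = 2.60, k = 0.0150 h⁻¹)
    Z ⇌ D (K = 0.880, k = 0.310 h⁻¹)
    L → Q (k = 0.0510 h⁻¹)
    2 Z → G (k = 5.60 L mol⁻¹ h⁻¹)

The rate constant of Z turning into X over that of Z turning into L is 0.0441, a share of 4.22% at the start. Counted in units of my b, this flask stands at 1.55 at the early time and 3.00 at the late one. A neighbour flask charged with 25 mM of Z, all else held, gives 4.25% and 8.34%, which are 1.55 and 3.03 in the same units.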